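**Plan**
- Retrosynthesis: the 7-OH is unmasked last. The C2–C3 bond of the pyranone ring (ring C) is then cut back to a diazoketone, next the aryl–O–CH2 ether bond, and finally the aryl–prenyl bonds.
- Enabling feature: C2 is both benzylic to ring B and bound to the ring oxygen O1, and C3 is alpha to the C4 ketone. C3 can therefore be a ketocarbenoid and C2–H an activated ether C–H bond at the end of the chain C3–C4–C4a–C8a–O1–C2.
- Forward: the ring A ketone (C-prenylation, 7-O-silylation) and the chroman alcohol of ring B (bromination, Stille prenylation, reduction) are joined by Mitsunobu etherification. The acetyl group is then turned into a diazoketone, and C–H insertion closes ring C last.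
- Stereochemistry: the only stereocenter, C2, is created in the insertion step from a prochiral OCH2 group under control of a chiral dirhodium carboxylate.
- Helper groups: the triisopropylsilyl ether on O7 keeps the phenol out of the carbenoid step and is removed at the end. The diazo group leaves as N2.

Key step: step 8

Assumption: 2,2-dimethylchroman-6-carbaldehyde (6) and tributyl(3-methylbut-2-en-1-yl)stannane (9) are taken as catalogue compounds. Flavanone numbering (O1, C2, C3, C4, C4a, C5 to C8, C8a) is used for the target and its precursors.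

**Step 1**
Reactants: 1 2,4-dihydroxyacetophenone; 2 prenyl bromide (1-bromo-3-methylbut-2-ene)
Product: 3 1-[2,4-dihydroxy-3-(3-methylbut-2-en-1-yl)phenyl]ethan-1-one
Conditions: KOH (10% aq.), 0 °C to rt
Reagents that add atoms: prenyl bromide 2, CC(C)=CCBr
Why: Phenoxide C-allylation: in water the solvated resorcinolate reacts at carbon, and C3, ortho to both oxygens, is the most nucleophilic position.

**Step 2**
Reactants: 3; 4 chlorotriisopropylsilane
Product: 5 1-[2-hydroxy-3-(3-methylbut-2-en-1-yl)-4-(triisopropylsilyloxy)phenyl]ethan-1-one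
Conditions: imidazole, DMF, 0 °C to rt
Reagents that add atoms: chlorotriisopropylsilane 4, CC(C)[Si](Cl)(C(C)C)C(C)C
Why: Selective silylation: the 2-OH is held in a hydrogen bond to the acetyl carbonyl, so only the free 4-OH should be silylated.

**Step 3**
Reactants: 6 2,2-dimethylchroman-6-carbaldehyde; 7 bromine
Product: 8 8-bromo-2,2-dimethylchroman-6-carbaldehyde
Conditions: Br2, NaOAc, AcOH, rt
Reagents that add atoms: bromine 7, BrBr
Why: Electrophilic aromatic bromination: C8 is ortho to the ring oxygen, para to the C4 alkyl group and meta to the aldehyde, so all three directing effects converge there.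

**Step 4**
Reactants: 8; 9 tributyl(3-methylbut-2-en-1-yl)stannane
Product: 10 2,2-dimethyl-8-(3-methylbut-2-en-1-yl)chroman-6-carbaldehyde
Conditions: Pd(PPh3)4 (5 mol%), DMF, 90 °C
Reagents that add atoms: tributyl(3-methylbut-2-en-1-yl)stannane 9, CCCC[Sn](CCCC)(CCCC)CC=C(C)C
Why: Stille coupling: the allyl group is transferred from tin, and reductive elimination at the less substituted allyl terminus should give the linear prenyl arene; the aldehyde is tolerated.

**Step 5**
Reactants: 10
Product: 11 [2,2-dimethyl-8-(3-methylbut-2-en-1-yl)chroman-6-yl]methanol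
Conditions: NaBH4, MeOH, 0 °C
Reagents that add atoms: none
Why: Borohydride reduction of an aromatic aldehyde; the trisubstituted alkene and the chroman are inert.

**Step 6**
Reactants: 5; 11
Product: 12 1-[2-{[2,2-dimethyl-8-(3-methylbut-2-en-1-yl)chroman-6-yl]methoxy}-3-(3-methylbut-2-en-1-yl)-4-(triisopropylsilyloxy)phenyl]ethan-1-one
Conditions: PPh3, diisopropyl azodicarboxylate, THF, 0 °C to rt
Reagents that add atoms: alcohol 11, CC(C)=CCc1cc(CO)cc2c1OC(C)(C)CC2
Why: Mitsunobu etherification: the acidic chelated phenol protonates the betaine and its phenoxide displaces the primary, electron-rich benzylic oxyphosphonium; the neutral conditions spare the aryl silyl ether.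

**Step 7**
Reactants: 12; 13 2,2,2-trifluoroethyl trifluoroacetate; 14 methanesulfonyl azide
Product: 16 2-diazo-1-[2-{[2,2-dimethyl-8-(3-methylbut-2-en-1-yl)chroman-6-yl]methoxy}-3-(3-methylbut-2-en-1-yl)-4-(triisopropylsilyloxy)phenyl]ethan-1-one, via trifluoroacetyl ketone 15 (not isolated)
Conditions: LiN(SiMe3)2, THF, −78 °C, then 13; aq. HCl work-up; then 14, Et3N, H2O (1 equiv), MeCN, rt
Reagents that add atoms: methanesulfonyl azide 14, CS(=O)(=O)N=[N+]=[N-]; 2,2,2-trifluoroethyl trifluoroacetate 13, O=C(OCC(F)(F)F)C(F)(F)F (its atoms stay only in intermediate 15)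
Why: Regitz-type detrifluoroacetylative diazo transfer: the kinetic methyl ketone enolate is trifluoroacetylated, and the activated 1,3-diketone takes up the diazo group from the sulfonyl azide while the trifluoroacetyl group leaves on the sulfonamide.

**Step 8**
Reactants: 16
Product: 17 (2S)-2-[2,2-dimethyl-8-(3-methylbut-2-en-1-yl)chroman-6-yl]-8-(3-methylbut-2-en-1-yl)-7-(triisopropylsilyloxy)chroman-4-one
Conditions: Rh2(PTTL)4 (dirhodium tetrakis[N-phthaloyl-tert-leucinate], 1 mol%, its enantiomer chosen for the (2S) configuration of 17), CH2Cl2, slow addition of 16, 0 °C to rt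
Reagents that add atoms: none
Why: Loss of N2 from 16 at the divalent rhodium center gives an electrophilic ketocarbenoid at the future C3, which inserts into one of the two enantiotopic C–H bonds of the O–CH2–aryl group (the future C2) through a concerted, three-centred, hydride-transfer-like transition state, forming the C3–C2 bond with retention at carbon. The closest known reaction type is the intramolecular C–H insertion of 2-alkoxyphenyl diazoketones to chroman-4-ones under chiral dirhodium carboxylate catalysis. Ring C closes as a six-membered ring by 1,6-insertion; no five-membered alternative exists because O1 carries no hydrogen. The C2 stereocenter is catalyst-controlled, the chiral carboxylate pocket selecting one enantiotopic hydrogen; the sense of induction cannot be assigned with confidence beforehand and is to be fixed by a test run. The step needs chemoselectivity for C–H insertion over oxonium ylide formation with benzyl [1,2]-shift and over cyclopropanation of the prenyl groups: the C–H bond is doubly activated (alpha to O1 and benzylic to the para-alkoxy ring B), the aryl ether oxygen is a poor donor and rhodium instead of copper disfavours the ylide channel, the C8 prenyl group is meta to the carbenoid arm and cannot reach it, and slow addition at high dilution suppresses intermolecular reactions.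

**Step 9**
Reactants: 17
Product: 18 (2S)-2-[2,2-dimethyl-8-(3-methylbut-2-en-1-yl)chroman-6-yl]-7-hydroxy-8-(3-methylbut-2-en-1-yl)chroman-4-one
Conditions: Bu4NF, AcOH (1:1), THF, 0 °C
Reagents that add atoms: none
Why: Fluoride-induced cleavage of the aryl silyl ether; the acetic acid buffer should prevent base-induced retro-oxa-Michael opening of ring C, which would racemize C2.

**Compound list**
1 | 2,4-dihydroxyacetophenone | CC(=O)c1ccc(O)cc1O | starting material
2 | prenyl bromide (1-bromo-3-methylbut-2-ene) | CC(C)=CCBr | starting material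
3 | 1-[2,4-dihydroxy-3-(3-methylbut-2-en-1-yl)phenyl]ethan-1-one | CC(=O)c1ccc(O)c(CC=C(C)C)c1O | intermediate
4 | chlorotriisopropylsilane | CC(C)[Si](Cl)(C(C)C)C(C)C | starting material
5 | 1-[2-hydroxy-3-(3-methylbut-2-en-1-yl)-4-(triisopropylsilyloxy)phenyl]ethan-1-one | CC(=O)c1ccc(O[Si](C(C)C)(C(C)C)C(C)C)c(CC=C(C)C)c1O | intermediate
6 | 2,2-dimethylchroman-6-carbaldehyde | CC1(C)CCc2cc(C=O)ccc2O1 | starting material
7 | bromine | BrBr | starting material
8 | 8-bromo-2,2-dimethylchroman-6-carbaldehyde | CC1(C)CCc2cc(C=O)cc(Br)c2O1 | intermediate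
9 | tributyl(3-methylbut-2-en-1-yl)stannane | CCCC[Sn](CCCC)(CCCC)CC=C(C)C | starting material
10 | 2,2-dimethyl-8-(3-methylbut-2-en-1-yl)chroman-6-carbaldehyde | CC(C)=CCc1cc(C=O)cc2c1OC(C)(C)CC2 | intermediate
11 | [2,2-dimethyl-8-(3-methylbut-2-en-1-yl)chroman-6-yl]methanol | CC(C)=CCc1cc(CO)cc2c1OC(C)(C)CC2 | intermediate
12 | 1-[2-{[2,2-dimethyl-8-(3-methylbut-2-en-1-yl)chroman-6-yl]methoxy}-3-(3-methylbut-2-en-1-yl)-4-(triisopropylsilyloxy)phenyl]ethan-1-one | CC(=O)c1ccc(O[Si](C(C)C)(C(C)C)C(C)C)c(CC=C(C)C)c1OCc1cc(CC=C(C)C)c2OC(C)(C)CCc2c1 | intermediate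
13 | 2,2,2-trifluoroethyl trifluoroacetate | O=C(OCC(F)(F)F)C(F)(F)F | starting material
14 | methanesulfonyl azide | CS(=O)(=O)N=[N+]=[N-] | starting material
15 | 4,4,4-trifluoro-1-[2-{[2,2-dimethyl-8-(3-methylbut-2-en-1-yl)chroman-6-yl]methoxy}-3-(3-methylbut-2-en-1-yl)-4-(triisopropylsilyloxy)phenyl]butane-1,3-dione | FC(F)(F)C(=O)CC(=O)c1ccc(O[Si](C(C)C)(C(C)C)C(C)C)c(CC=C(C)C)c1OCc1cc(CC=C(C)C)c2OC(C)(C)CCc2c1 | intermediate
16 | 2-diazo-1-[2-{[2,2-dimethyl-8-(3-methylbut-2-en-1-yl)chroman-6-yl]methoxy}-3-(3-methylbut-2-en-1-yl)-4-(triisopropylsilyloxy)phenyl]ethan-1-one | [N-]=[N+]=CC(=O)c1ccc(O[Si](C(C)C)(C(C)C)C(C)C)c(CC=C(C)C)c1OCc1cc(CC=C(C)C)c2OC(C)(C)CCc2c1 | intermediate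
17 | (2S)-2-[2,2-dimethyl-8-(3-methylbut-2-en-1-yl)chroman-6-yl]-8-(3-methylbut-2-en-1-yl)-7-(triisopropylsilyloxy)chroman-4-one | CC(C)=CCc1cc([C@@H]2CC(=O)c3ccc(O[Si](C(C)C)(C(C)C)C(C)C)c(CC=C(C)C)c3O2)cc2c1OC(C)(C)CC2 | intermediate
18 | (2S)-2-[2,2-dimethyl-8-(3-methylbut-2-en-1-yl)chroman-6-yl]-7-hydroxy-8-(3-methylbut-2-en-1-yl)chroman-4-one | CC(C)=CCc1cc([C@@H]2CC(=O)c3ccc(O)c(CC=C(C)C)c3O2)cc2c1OC(C)(C)CC2 | target

**Step count**
Total steps: 9. Longest linear sequence: 7 (steps 3, 4, 5, 6, 7, 8 and 9, from 6).

**Steps most likely to fail**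

1. Step 8. The carbenoid may be diverted into oxonium ylide formation at O1 followed by a benzyl [1,2]-shift, or the catalyst may discriminate the two enantiotopic hydrogens insufficiently. Fallback (known chemistry): setting out from 5 and 10, pyrrolidine-mediated aldol condensation and oxa-Michael closure (pyrrolidine, EtOH, rt) should give the racemic 7-O-triisopropylsilyl flavanone F1. Kinetic resolution of this racemate by Noyori-type asymmetric transfer hydrogenation (RuCl(p-cymene)[TsDPEN], HCO2H/Et3N, with the ligand antipode that consumes the (2R)-ketone, assigned in a test run) should reduce the unwanted enantiomer to the (2R,4R)-cis-flavan-4-ol silyl ether F2 and leave the (2S)-ketone, which is separated by chromatography; the route is rejoined at 17. The same resolution could also upgrade partially enriched 17.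

2. Step 1. Alkylation may be spread over O-alkylation, attack at C5 and double prenylation, leaving little of the C3 isomer. Fallback: setting out from 1, alkylation of the free 4-OH with 3-chloro-3-methylbut-1-yne (K2CO3, KI, acetone, reflux) should give the 1,1-dimethylpropargyl ether F3. Semihydrogenation (H2, Pd/CaCO3 poisoned with Pb(OAc)2, quinoline, EtOAc) should give the 1,1-dimethylallyl ether F4. Aromatic Claisen rearrangement (N,N-diethylaniline, heat) into the position between the two oxygens comes back to the route at 3.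

3. Step 6. Activation of the hindered, hydrogen-bonded phenol may be too slow, so that the benzylic oxyphosphonium is consumed by other nucleophiles. Fallback: setting out from 11, Appel bromination (CBr4, PPh3, CH2Cl2, 0 °C) should give the benzylic bromide F5. Williamson etherification of 5 with this bromide (K2CO3, acetone, reflux) comes back to the route at 12.

**Further compounds**
F1 | step 8 | racemic 2-[2,2-dimethyl-8-(3-methylbut-2-en-1-yl)chroman-6-yl]-8-(3-methylbut-2-en-1-yl)-7-(triisopropylsilyloxy)chroman-4-one | CC(C)=CCc1cc(C2CC(=O)c3ccc(O[Si](C(C)C)(C(C)C)C(C)C)c(CC=C(C)C)c3O2)cc2c1OC(C)(C)CC2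
F2 | step 8 | (2R,4R)-2-[2,2-dimethyl-8-(3-methylbut-2-en-1-yl)chroman-6-yl]-8-(3-methylbut-2-en-1-yl)-7-(triisopropylsilyloxy)chroman-4-ol | CC(C)=CCc1cc([C@H]2C[C@@H](O)c3ccc(O[Si](C(C)C)(C(C)C)C(C)C)c(CC=C(C)C)c3O2)cc2c1OC(C)(C)CC2
F3 | step 1 | 1-[2-hydroxy-4-(2-methylbut-3-yn-2-yloxy)phenyl]ethan-1-one | CC(=O)c1ccc(OC(C)(C)C#C)cc1O
F4 | step 1 | 1-[2-hydroxy-4-(2-methylbut-3-en-2-yloxy)phenyl]ethan-1-one | CC(=O)c1ccc(OC(C)(C)C=C)cc1O
F5 | step 6 | 6-(bromomethyl)-2,2-dimethyl-8-(3-methylbut-2-en-1-yl)chroman | CC(C)=CCc1cc(CBr)cc2c1OC(C)(C)CC2
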